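**Plan**

- Retrosynthesis: the butanoate acyl–O bond at C6 is cut last; then C11–C12 (α-sulfonyl carbanion at C11 plus a chiral vinyl epoxide carrying C12–C16); then ring B at C5–C6 and C8–C9 in one operation; then C9=C11 (olefination) and C9–C10 (asymmetric allylation of 2,2,6-trimethylcyclohexanone).
- Enabling feature: in ring B the acyloxy carbon C6 lies between the ring-fusion CH (C5) and the C7=C8 double bond, so ring B is the syn-hydration product of a C5=C6–C7=C8 cyclohexa-1,3-diene. That diene is a [3+3] union of a crotyl unit (C6–C7–C8, methyl C17) with C9–C10–C5, where C5 is a ketone that cannot enolise (quaternary C4 and C10 on both sides) and C9 is the β-carbon of a vinyl sulfone.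
- Forward: ring A is bought as 2,2,6-trimethylcyclohexanone and receives the C10 quaternary centre and the C9=C11 vinyl sulfone; ring B is closed in one step by Michael addition/Wittig olefination with a crotyl ylide; hydroboration, side-chain coupling at C11, desulfonylation and acylation finish the route.
- Stereochemistry: C10 from ligand-controlled decarboxylative allylation; C9 by 1,2-induction from C10 in the Michael step; C5 and C6 together by syn hydroboration on the α-face; C13 from a Sharpless epoxidation, carried through unchanged.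

Key step: step 6

Remark: atom numbers are labdane numbers (C17 is the methyl on C8, C20 the methyl on C10); the (R)-ligand of step 2 is assumed to give the (R)-ketone, as the mirror image of the established (S)-ligand to (S)-ketone relation for 2-allyl-2-alkylcyclohexanones.

**Route**

Step 1
Reactants: 1 2,2,6-trimethylcyclohexan-1-one; 2 allyl chloroformate
Product: 4 prop-2-en-1-yl 2,6,6-trimethylcyclohex-1-en-1-yl carbonate, via lithium enolate 3 (not isolated)
Conditions: LiHMDS, TMEDA, THF, 0 °C; then 2, −78 → 23 °C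
Reagents that add atoms: none
Why: The only enolisable α-position gives a single lithium enolate, and O-acylation of this hindered enolate by the chloroformate in THF/TMEDA gives the enol carbonate.

Step 2
Reactants: 4 prop-2-en-1-yl 2,6,6-trimethylcyclohex-1-en-1-yl carbonate
Product: 5 (2R)-2,6,6-trimethyl-2-(prop-2-en-1-yl)cyclohexan-1-one
Conditions: Pd2(dba)3 (2.5 mol %), (R)-t-Bu-PHOX [(R)-4-tert-butyl-2-(2-diphenylphosphanylphenyl)-4,5-dihydrooxazole] (6.25 mol %), THF, 25 °C
Reagents that add atoms: none
Why: Decarboxylative asymmetric allylic alkylation (Tsuji type) by zerovalent palladium: ionisation and loss of CO2 give a π-allylpalladium enolate that recombines at carbon, and the chiral phosphinooxazoline ligand sets the quaternary centre C10 as (R).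

Step 3
Reactants: 5 (2R)-2,6,6-trimethyl-2-(prop-2-en-1-yl)cyclohexan-1-one
Product: 6 (2R)-2,6,6-trimethyl-2-[(1E)-prop-1-en-1-yl]cyclohexan-1-one
Conditions: RuHCl(CO)(PPh3)3 (5 mol %), toluene, 80 °C
Reagents that add atoms: none
Why: Ruthenium hydride-catalysed alkene isomerisation stops at the propenyl stage because the quaternary α-carbon blocks further migration.

Step 4
Reactants: 6 (2R)-2,6,6-trimethyl-2-[(1E)-prop-1-en-1-yl]cyclohexan-1-one
Product: 8 (1R)-1,3,3-trimethyl-2-oxocyclohexane-1-carbaldehyde, via ozonide 7 (not isolated)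
Conditions: O3, CH2Cl2, −78 °C; then Me2S, −78 → 23 °C
Reagents that add atoms: ozone, [O-][O+]=O
Why: Ozonolysis with reductive work-up cleaves the propenyl double bond to the non-enolisable β-keto aldehyde and leaves the quaternary stereocentre untouched.

Step 5
Reactants: 8 (1R)-1,3,3-trimethyl-2-oxocyclohexane-1-carbaldehyde; 9 diethyl [(phenylsulfonyl)methyl]phosphonate
Product: 10 (2R)-2,6,6-trimethyl-2-[(E)-2-(phenylsulfonyl)ethenyl]cyclohexan-1-one
Conditions: LiCl, DBU, MeCN, 0 → 23 °C
Reagents that add atoms: none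
Why: Horner–Wadsworth–Emmons olefination under Masamune–Roush conditions is mild enough to avoid retro-Claisen loss of the formyl group and gives the (E)-vinyl sulfone, while the hindered ketone does not react.

Step 6
Reactants: 10 (2R)-2,6,6-trimethyl-2-[(E)-2-(phenylsulfonyl)ethenyl]cyclohexan-1-one; 11 [(2E)-but-2-en-1-yl](triphenyl)phosphonium chloride
Product: 13 11-(phenylsulfonyl)drima-5,7-diene [(4aR,5S)-1,1,4a,6-tetramethyl-5-[(phenylsulfonyl)methyl]-1,2,3,4,4a,5-hexahydronaphthalene], via allylic ylide 12 (not isolated)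
Conditions: 11, KHMDS, THF, −78 → 0 °C; then 10, −78 → 23 °C; then 60 °C
Reagents that add atoms: none
Why: Proposed new method: the crotyl ylide should add through its γ-carbon (C8) to the β-carbon (C9) of the vinyl sulfone, the α-sulfonyl carbanion so formed is quenched by transfer of the acidic C8 proton to give allylic ylide 12, and 12 closes ring B by intramolecular Wittig olefination of the ring ketone (C5=C6), giving the cyclohexa-1,3-diene directly. The closest known reaction type is the Michael addition/intramolecular Wittig [3+3] annulation of allylidenephosphoranes with α,β-unsaturated ketones to cyclohexa-1,3-dienes, in which the ketone that undergoes the Wittig step is also the activating group; here activation (sulfone) and ring closure (isolated ketone on the quaternary carbon) are separated, which has not been shown. Ring B closes by 6-exo-trig attack of the ylide carbon C6 on the ketone carbon C5, and collapse of the oxaphosphetane with loss of Ph3PO makes the closure irreversible. The one new stereocentre, C9, is set in the Michael step by the adjacent quaternary C10: with the vinyl group axial on ring A and C11 turned over the ring CH2 (C1) side, away from the syn-axial C4 methyl, only the outer face of C9 is open, and attack there gives the 9α-H configuration of the target. The step needs γ- over α-attack of the ambident ylide (only the γ-adduct can cyclise and the α-adduct can revert), chemoselectivity (the sulfone is inert to the ylide, and the non-enolisable ketone is too hindered to undergo intermolecular Wittig reaction) and a temperature low enough to avoid a 1,5-hydrogen shift in the diene.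

Step 7
Reactants: 13 11-(phenylsulfonyl)drima-5,7-diene
Product: 15 11-(phenylsulfonyl)drim-7-en-6α-ol, via allylic borane 14 (not isolated)
Conditions: BH3·THF (1.1 equiv), THF, 0 °C; then aq. NaOH, H2O2, 0 → 23 °C
Reagents that add atoms: hydrogen peroxide, OO
Why: Hydroboration–oxidation of a homoannular 5,7-diene, as known for steroidal 5,7-dienes, puts boron on C6 and hydrogen on C5 from the α-face (the β-face is shielded by the axial methyls on C4 and C10 and by the C9 side chain), giving the 6α-alcohol with trans ring fusion; addition across C7=C8 is disfavoured because it would force the C8 methyl into a 1,3-diaxial relation with the C10 methyl.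

Step 8
Reactants: 16 2-methylprop-2-en-1-ol
Product: 17 [(2S)-2-methyloxiran-2-yl]methanol
Conditions: Ti(Oi-Pr)4 (5 mol %), L-(+)-diisopropyl tartrate (6 mol %), cumene hydroperoxide, 4 Å molecular sieves, CH2Cl2, −20 °C
Reagents that add atoms: cumene hydroperoxide, CC(C)(OO)c1ccccc1
Why: Sharpless asymmetric epoxidation of the 2-substituted allylic alcohol; the L-(+)-tartrate delivers oxygen to the face that gives the (S)-epoxy alcohol.

Step 9
Reactants: 17 [(2S)-2-methyloxiran-2-yl]methanol
Product: 18 (2R)-2-methyloxirane-2-carbaldehyde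
Conditions: (COCl)2, DMSO, CH2Cl2, −78 °C; then Et3N, −78 → 0 °C; careful distillation
Reagents that add atoms: none
Why: Swern oxidation gives the non-enolisable epoxy aldehyde without touching the quaternary epoxide centre (the descriptor changes only through the priority rules).

Step 10
Reactants: 18 (2R)-2-methyloxirane-2-carbaldehyde; 19 methyl(triphenyl)phosphonium bromide
Product: 20 (2S)-2-ethenyl-2-methyloxirane
Conditions: 19, KHMDS, THF, 0 °C; then 18, 0 → 23 °C; product distilled off with THF and used as the solution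
Reagents that add atoms: none
Why: Wittig methylenation converts the aldehyde into the vinyl group without affecting the stereocentre, and co-distillation with THF avoids loss of the volatile epoxide.

Step 11
Reactants: 15 11-(phenylsulfonyl)drim-7-en-6α-ol; 20 (2S)-2-ethenyl-2-methyloxirane
Product: 22 (13R)-11-(phenylsulfonyl)labda-7,14-diene-6α,13-diol (both C11 epimers), via dilithio sulfone 21 (not isolated)
Conditions: n-BuLi (2.2 equiv), THF–DMPU, −78 °C; then 20 (THF solution), −78 → 0 °C; then H2O
Reagents that add atoms: none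
Why: The α-sulfonyl carbanion of the alkoxide/carbanion dianion opens the 2,2-disubstituted epoxide at its unhindered CH2 (SN2 epoxide opening by a lithiated sulfone), forming C11–C12 and carrying the tertiary carbinol centre C13 in unchanged as (R); the new sulfonyl-bearing centre is removed in the next step.

Step 12
Reactants: 22 (13R)-11-(phenylsulfonyl)labda-7,14-diene-6α,13-diol
Product: 23 (13R)-labda-7,14-diene-6α,13-diol
Conditions: Na(Hg) (6 % Na), Na2HPO4, MeOH–THF, −20 → 0 °C
Reagents that add atoms: none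
Why: Reductive desulfonylation with sodium amalgam cleaves the C–S bond by electron transfer and protonation, and the alkenes and both alcohols are inert (no β-leaving group is present).

Step 13
Reactants: 23 (13R)-labda-7,14-diene-6α,13-diol; 24 butanoic anhydride
Product: 25 (13R)-13-hydroxylabda-7,14-dien-6α-yl butanoate [(1S,4S,4aR,8aS)-4-[(3R)-3-hydroxy-3-methylpent-4-en-1-yl]-3,4a,8,8-tetramethyl-1,4,4a,5,6,7,8,8a-octahydronaphthalen-1-yl butanoate]
Conditions: 24 (1.5 equiv), DMAP (cat.), Et3N, CH2Cl2, 0 → 23 °C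
Reagents that add atoms: none
Why: DMAP-catalysed acylation esterifies the secondary equatorial 6α-hydroxyl, while the tertiary allylic 13-hydroxyl does not react under these conditions.

**Compound list**

1 | 2,2,6-trimethylcyclohexan-1-one (racemic) | CC1CCCC(C)(C)C1=O | starting material
2 | allyl chloroformate | C=CCOC(=O)Cl | starting material
3 | lithium 2,6,6-trimethylcyclohex-1-en-1-olate | [Li+].[O-]C1=C(C)CCCC1(C)C | intermediate (not isolated)
4 | prop-2-en-1-yl 2,6,6-trimethylcyclohex-1-en-1-yl carbonate | C=CCOC(=O)OC1=C(C)CCCC1(C)C | intermediate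
5 | (2R)-2,6,6-trimethyl-2-(prop-2-en-1-yl)cyclohexan-1-one | C=CC[C@@]1(C)CCCC(C)(C)C1=O | intermediate
6 | (2R)-2,6,6-trimethyl-2-[(1E)-prop-1-en-1-yl]cyclohexan-1-one | C/C=C/[C@@]1(C)CCCC(C)(C)C1=O | intermediate
7 | 3-methyl-5-[(1R)-1,3,3-trimethyl-2-oxocyclohexyl]-1,2,4-trioxolane (secondary ozonide) | CC1OOC(O1)[C@@]2(C)CCCC(C)(C)C2=O | intermediate (not isolated)
8 | (1R)-1,3,3-trimethyl-2-oxocyclohexane-1-carbaldehyde | O=C[C@@]1(C)CCCC(C)(C)C1=O | intermediate
9 | diethyl [(phenylsulfonyl)methyl]phosphonate | CCOP(=O)(CS(=O)(=O)c1ccccc1)OCC | starting material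
10 | (2R)-2,6,6-trimethyl-2-[(E)-2-(phenylsulfonyl)ethenyl]cyclohexan-1-one | O=S(=O)(c1ccccc1)/C=C/[C@@]2(C)CCCC(C)(C)C2=O | intermediate
11 | [(2E)-but-2-en-1-yl](triphenyl)phosphonium chloride | C/C=C/C[P+](c1ccccc1)(c1ccccc1)c1ccccc1.[Cl-] | starting material
12 | triphenyl{(4S)-3-methyl-5-(phenylsulfonyl)-4-[(1R)-1,3,3-trimethyl-2-oxocyclohexyl]pent-2-en-1-ylidene}phosphorane | O=S(=O)(c1ccccc1)C[C@@H](C(C)=CC=P(c1ccccc1)(c1ccccc1)c1ccccc1)[C@@]1(C)CCCC(C)(C)C1=O | intermediate (not isolated)
13 | 11-(phenylsulfonyl)drima-5,7-diene; (4aR,5S)-1,1,4a,6-tetramethyl-5-[(phenylsulfonyl)methyl]-1,2,3,4,4a,5-hexahydronaphthalene | O=S(=O)(c1ccccc1)C[C@H]2C(C)=CC=C3C(C)(C)CCC[C@]23C | intermediate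
14 | [11-(phenylsulfonyl)drim-7-en-6α-yl]borane (5α-H) | O=S(=O)(c1ccccc1)C[C@H]2C(C)=C[C@H](B)[C@H]3C(C)(C)CCC[C@]23C | intermediate (not isolated)
15 | 11-(phenylsulfonyl)drim-7-en-6α-ol (5α-H, 9α-H, 10β-methyl) | O=S(=O)(c1ccccc1)C[C@H]2C(C)=C[C@H](O)[C@H]3C(C)(C)CCC[C@]23C | intermediate
16 | 2-methylprop-2-en-1-ol | C=C(C)CO | starting material
17 | [(2S)-2-methyloxiran-2-yl]methanol | OC[C@@]1(C)CO1 | intermediate
18 | (2R)-2-methyloxirane-2-carbaldehyde | O=C[C@@]1(C)CO1 | intermediate
19 | methyl(triphenyl)phosphonium bromide | C[P+](c1ccccc1)(c1ccccc1)c1ccccc1.[Br-] | starting material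
20 | (2S)-2-ethenyl-2-methyloxirane | C=C[C@@]1(C)CO1 | intermediate
21 | dilithium salt of 15 (6-alkoxide and C11 α-sulfonyl carbanion) | O=S(=O)(c1ccccc1)[CH-][C@H]2C(C)=C[C@H]([O-])[C@H]3C(C)(C)CCC[C@]23C.[Li+].[Li+] | intermediate (not isolated)
22 | (13R)-11-(phenylsulfonyl)labda-7,14-diene-6α,13-diol (both C11 epimers) | C=C[C@](C)(O)CC(S(=O)(=O)c1ccccc1)[C@H]2C(C)=C[C@H](O)[C@H]3C(C)(C)CCC[C@]23C | intermediate
23 | (13R)-labda-7,14-diene-6α,13-diol | C=C[C@](C)(O)CC[C@H]1C(C)=C[C@H](O)[C@H]2C(C)(C)CCC[C@]12C | intermediate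
24 | butanoic anhydride | CCCC(=O)OC(=O)CCC | starting material
25 | (13R)-13-hydroxylabda-7,14-dien-6α-yl butanoate (5S,6S,9S,10R,13R) | C=C[C@](C)(O)CC[C@H]1C(C)=C[C@H](OC(=O)CCC)[C@H]2C(C)(C)CCC[C@]12C | target

**Summary**

Total step count: 13. Longest linear sequence: 10 steps (steps 1–7 and 11–13); the epoxide branch (steps 8–10) joins at step 11.

**Steps most likely to fail**

Step 6. What may go wrong: the Michael addition at the neopentyl β-carbon stalls or runs through the α-carbon of the ylide, the Wittig closure on the doubly neopentyl ketone does not take place, or the facial selectivity at C9 is poor. The fallback uses known reactions only, sets out from 5 and returns at 13. Ozonolysis of the allyl group of 5 with oxidative work-up (O3; then H2O2) gives 2-[(1R)-1,3,3-trimethyl-2-oxocyclohexyl]acetic acid F1. Esterification (EDC, DMAP) with (E)-but-2-en-1-ol gives (2E)-but-2-en-1-yl 2-[(1R)-1,3,3-trimethyl-2-oxocyclohexyl]acetate F2. Ireland–Claisen rearrangement (LDA, Me3SiCl, THF, −78 → 60 °C) forms the C8–C9 bond and gives 3-methyl-2-[(1R)-1,3,3-trimethyl-2-oxocyclohexyl]pent-4-enoic acid F3, which Me3SiCHN2 converts into methyl 3-methyl-2-[(1R)-1,3,3-trimethyl-2-oxocyclohexyl]pent-4-enoate F4. A Me2AlCl-promoted intramolecular carbonyl-ene reaction of the terminal alkene with the ring ketone forms the C5–C6 bond and the C7=C8 double bond in methyl 5-hydroxydrim-7-en-11-oate F5. Dehydration with the Burgess reagent (only C6 carries β-hydrogens) gives the diene ester; because C9 is now α to the ester, its configuration is set by deprotonation with LDA and kinetic protonation on the α-face, giving methyl drima-5,7-dien-11-oate F6. LiAlH4 reduction gives drima-5,7-dien-11-ol F7, PhSSPh/Bu3P gives 11-(phenylsulfanyl)drima-5,7-diene F8, and oxidation at sulfur ((NH4)6Mo7O24 cat., H2O2) gives 13.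

Step 7. What may go wrong: borane adds to the C7=C8 bond, adds twice, or attacks from the β-face. The fallback sets out from 13 and returns at 15 through the ketone. Epoxidation of 13 with mCPBA (NaHCO3), expected on the α-face of C5=C6, gives 5α,6α-epoxy-11-(phenylsulfonyl)drim-7-ene F9. Oxidative opening with CrO3 in aqueous acetone gives 5α-hydroxy-11-(phenylsulfonyl)drim-7-en-6-one F10. SmI2 (THF–MeOH) removes the hydroxyl α to the ketone, and protonation of the dienolate gives the trans-fused 11-(phenylsulfonyl)drim-7-en-6-one F11. Meerwein–Ponndorf–Verley reduction (Al(Oi-Pr)3, i-PrOH, reflux) equilibrates the allylic alcohols and should end at the equatorial 6α-alcohol 15.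

Step 11. What may go wrong: the hindered carbanion fails to open the epoxide or attacks the vinyl terminus in an SN2′ sense, or the volatile epoxide 20 is lost. The fallback sets out from 15 and 17, makes the vinyl group last and returns at 25. Silylation of 17 (TBSCl, imidazole) gives tert-butyl(dimethyl){[(2R)-2-methyloxiran-2-yl]methoxy}silane F12, a non-volatile epoxide without an allylic position. The dianion of 15 (n-BuLi, THF–DMPU) opens it at CH2 to give (13R)-14-(tert-butyldimethylsilyloxy)-11-(phenylsulfonyl)-15-norlabd-7-ene-6α,13-diol F13. Na(Hg) gives (13R)-14-(tert-butyldimethylsilyloxy)-15-norlabd-7-ene-6α,13-diol F14. Acylation with 24 (DMAP, Et3N) gives (13R)-14-(tert-butyldimethylsilyloxy)-13-hydroxy-15-norlabd-7-en-6α-yl butanoate F15, and Bu4NF gives (13R)-13,14-dihydroxy-15-norlabd-7-en-6α-yl butanoate F16. Parikh–Doering oxidation (SO3·pyridine, DMSO, i-Pr2NEt) gives (13R)-13-hydroxy-14-oxo-15-norlabd-7-en-6α-yl butanoate F17, and Wittig methylenation (Ph3P=CH2) gives 25.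

**Further compounds**

F1 | step 6 | 2-[(1R)-1,3,3-trimethyl-2-oxocyclohexyl]acetic acid | OC(=O)C[C@@]1(C)CCCC(C)(C)C1=O
F2 | step 6 | (2E)-but-2-en-1-yl 2-[(1R)-1,3,3-trimethyl-2-oxocyclohexyl]acetate | C/C=C/COC(=O)C[C@@]1(C)CCCC(C)(C)C1=O
F3 | step 6 | 3-methyl-2-[(1R)-1,3,3-trimethyl-2-oxocyclohexyl]pent-4-enoic acid (diastereomers) | C=CC(C)C(C(=O)O)[C@@]1(C)CCCC(C)(C)C1=O
F4 | step 6 | methyl 3-methyl-2-[(1R)-1,3,3-trimethyl-2-oxocyclohexyl]pent-4-enoate (diastereomers) | C=CC(C)C(C(=O)OC)[C@@]1(C)CCCC(C)(C)C1=O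
F5 | step 6 | methyl 5-hydroxydrim-7-en-11-oate (C5 and C9 epimers) | COC(=O)C1C(C)=CCC2(O)C(C)(C)CCC[C@]12C
F6 | step 6 | methyl drima-5,7-dien-11-oate (9α-H) | COC(=O)[C@H]1C(C)=CC=C2C(C)(C)CCC[C@]12C
F7 | step 6 | drima-5,7-dien-11-ol | OC[C@H]1C(C)=CC=C2C(C)(C)CCC[C@]12C
F8 | step 6 | 11-(phenylsulfanyl)drima-5,7-diene | c1ccccc1SC[C@H]2C(C)=CC=C3C(C)(C)CCC[C@]23C
F9 | step 7 | 5α,6α-epoxy-11-(phenylsulfonyl)drim-7-ene | O=S(=O)(c1ccccc1)C[C@H]2C(C)=C[C@@H]3O[C@@]34C(C)(C)CCC[C@]24C
F10 | step 7 | 5α-hydroxy-11-(phenylsulfonyl)drim-7-en-6-one | O=S(=O)(c1ccccc1)C[C@H]2C(C)=CC(=O)[C@@]3(O)C(C)(C)CCC[C@]23C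
F11 | step 7 | 11-(phenylsulfonyl)drim-7-en-6-one (5α-H) | O=S(=O)(c1ccccc1)C[C@H]2C(C)=CC(=O)[C@H]3C(C)(C)CCC[C@]23C
F12 | step 11 | tert-butyl(dimethyl){[(2R)-2-methyloxiran-2-yl]methoxy}silane | CC(C)(C)[Si](C)(C)OC[C@@]1(C)CO1
F13 | step 11 | (13R)-14-(tert-butyldimethylsilyloxy)-11-(phenylsulfonyl)-15-norlabd-7-ene-6α,13-diol (both C11 epimers) | CC(C)(C)[Si](C)(C)OC[C@](C)(O)CC(S(=O)(=O)c1ccccc1)[C@H]2C(C)=C[C@H](O)[C@H]3C(C)(C)CCC[C@]23C
F14 | step 11 | (13R)-14-(tert-butyldimethylsilyloxy)-15-norlabd-7-ene-6α,13-diol | CC(C)(C)[Si](C)(C)OC[C@](C)(O)CC[C@H]1C(C)=C[C@H](O)[C@H]2C(C)(C)CCC[C@]12C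
F15 | step 11 | (13R)-14-(tert-butyldimethylsilyloxy)-13-hydroxy-15-norlabd-7-en-6α-yl butanoate | CC(C)(C)[Si](C)(C)OC[C@](C)(O)CC[C@H]1C(C)=C[C@H](OC(=O)CCC)[C@H]2C(C)(C)CCC[C@]12C
F16 | step 11 | (13R)-13,14-dihydroxy-15-norlabd-7-en-6α-yl butanoate | OC[C@](C)(O)CC[C@H]1C(C)=C[C@H](OC(=O)CCC)[C@H]2C(C)(C)CCC[C@]12C
F17 | step 11 | (13R)-13-hydroxy-14-oxo-15-norlabd-7-en-6α-yl butanoate | O=C[C@](C)(O)CC[C@H]1C(C)=C[C@H](OC(=O)CCC)[C@H]2C(C)(C)CCC[C@]12C
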